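**Assumption:** the target has no stereocentre and no stereogenic double bond, so no enantiocontrol is needed; the only stereo element on the way is the E double bond of chalcone 12, which is consumed again.

## Retrosynthetic overview

1. Target 16 comes from flavone 14 (6,2'-di-O-benzyl, 5-O-methyl) by hydrogenolysis, then carbonyl-chelation-directed cleavage of the 5-O-methyl group only.
2. Ring C is the only ring built: oxidative cyclisation of 2'-hydroxychalcone 12 closes the O1–C2 bond and sets the C2=C3 double bond.
3. Key C–C bond (flavone C2–C3): intermolecular Claisen–Schmidt aldol condensation of ring A acetophenone 7 with ring B aldehyde 10.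
4. Acetophenone 7 comes from 3,4,5-trimethoxyphenol by O-methylation, Friedel–Crafts acetylation with ortho-demethylation, Elbs para-hydroxylation and selective benzylation.
5. Aldehyde 10 comes from 2,6-dimethoxybenzaldehyde by mono-demethylation and benzylation; rings A and B are bought as benzenes.

## Route

**Step 1**
Reactants: 1 3,4,5-trimethoxyphenol
Product: 2 1,2,3,5-tetramethoxybenzene
Conditions: MeI (1.5 equiv), K2CO3 (2 equiv), acetone, reflux, 6 h
Reagents that add atoms: iodomethane, CI
Why: Williamson O-methylation of the single free phenol is clean because no other nucleophilic site is present.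

**Step 2**
Reactants: 2 1,2,3,5-tetramethoxybenzene
Product: 4 2-hydroxy-3,4,6-trimethoxyacetophenone, via 2,3,4,6-tetramethoxyacetophenone 3 (not isolated)
Conditions: AcCl (1.5 equiv), AlCl3 (3 equiv), Et2O, 0 °C → reflux, 24 h; then ice/2 M HCl
Reagents that add atoms: acetyl chloride, CC(Cl)=O
Why: Friedel–Crafts acylation occurs at one of the two equivalent free positions, and AlCl3 then cleaves the more congested ortho-methoxy group (between the acetyl and a neighbouring methoxy) through a six-membered aluminium chelate.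

**Step 3**
Reactants: 4 2-hydroxy-3,4,6-trimethoxyacetophenone
Product: 6 2,5-dihydroxy-3,4,6-trimethoxyacetophenone, via aryl sulfate ArOSO3K 5 (not isolated)
Conditions: K2S2O8 (1.1 equiv), 10% aq KOH, 0 °C → rt, 24 h; acidify to pH 4 and extract unreacted 4; then conc. HCl, Na2SO3, 90 °C, 1 h, under N2
Reagents that add atoms: potassium peroxodisulfate, [K+].[K+].[O-]S(=O)(=O)OOS(=O)(=O)[O-]
Why: Elbs persulfate oxidation attacks the phenoxide at its only free position, which is para to the phenol oxygen, and acid hydrolysis of the aryl sulfate releases the hydroquinone.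

**Step 4**
Reactants: 6 2,5-dihydroxy-3,4,6-trimethoxyacetophenone
Product: 7 5-benzyloxy-2-hydroxy-3,4,6-trimethoxyacetophenone
Conditions: BnBr (1.05 equiv), K2CO3 (1.2 equiv), acetone, reflux, 5 h, under N2
Reagents that add atoms: benzyl bromide, BrCc1ccccc1
Why: In this Williamson etherification the 2-OH is held in a hydrogen bond to the ketone and stays unreactive, so one equivalent of BnBr alkylates only the 5-OH.

**Step 5**
Reactants: 8 2,6-dimethoxybenzaldehyde
Product: 9 2-hydroxy-6-methoxybenzaldehyde
Conditions: AlCl3 (1.5 equiv), CH2Cl2, 0 °C → rt, 6 h; then 1 M HCl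
Reagents that add atoms: none
Why: Chelation-directed ether cleavage by AlCl3 removes one ortho-methyl group, and the resulting aluminium phenoxide chelate deactivates the aldehyde towards a second cleavage.

**Step 6**
Reactants: 9 2-hydroxy-6-methoxybenzaldehyde
Product: 10 2-benzyloxy-6-methoxybenzaldehyde
Conditions: BnBr (1.1 equiv), K2CO3 (1.5 equiv), DMF, 60 °C, 4 h
Reagents that add atoms: benzyl bromide, BrCc1ccccc1
Why: Williamson benzylation in DMF overcomes the hydrogen bond of the salicylaldehyde OH, and the benzyl ether keeps the aldehyde electrophilic in the following base step.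

**Step 7**
Reactants: 7 5-benzyloxy-2-hydroxy-3,4,6-trimethoxyacetophenone; 10 2-benzyloxy-6-methoxybenzaldehyde (1.2 equiv)
Product: 12 (E)-1-(5-benzyloxy-2-hydroxy-3,4,6-trimethoxyphenyl)-3-(2-benzyloxy-6-methoxyphenyl)prop-2-en-1-one, via racemic aldol adduct 11 (not isolated)
Conditions: KOH (50% aq, 10 equiv), EtOH, rt, 48–72 h, under N2; then cold 2 M HCl
Reagents that add atoms: none
Why: Claisen–Schmidt crossed aldol condensation of the methyl ketone enolate with a non-enolisable aldehyde, followed by E1cB dehydration, gives the conjugated E enone as the thermodynamic product, so the carbinol stereocentre of 11 is lost.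

**Step 8**
Reactants: 12 (E)-2'-hydroxychalcone
Product: 14 6,2'-bis(benzyloxy)-5,7,8,6'-tetramethoxyflavone, via racemic flavanone 13 (not isolated)
Conditions: I2 (0.1 equiv), DMSO, 120 °C, 3 h; then aq Na2S2O3
Reagents that add atoms: none
Why: Iodine-catalysed oxidative cyclisation proceeds by oxa-Michael closure of the 2'-phenol to the flavanone, α-iodination and loss of HI, with DMSO re-oxidising HI to I2, and the flavanone stereocentre disappears in the aromatic pyranone.

**Step 9**
Reactants: 14 6,2'-bis(benzyloxy)-5,7,8,6'-tetramethoxyflavone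
Product: 15 6,2'-dihydroxy-5,7,8,6'-tetramethoxyflavone
Conditions: H2 (1 atm), 10% Pd/C, EtOAc–MeOH 1:1, rt, 3–5 h, monitored by TLC
Reagents that add atoms: none
Why: Catalytic hydrogenolysis cleaves both aryl benzyl ethers under neutral conditions while the methyl ethers and the conjugated chromone double bond are inert at 1 atm.

**Step 10**
Reactants: 15 6,2'-dihydroxy-5,7,8,6'-tetramethoxyflavone
Product: 16 5,6,2'-trihydroxy-7,8,6'-trimethoxyflavone
Conditions: BCl3 (1 M in CH2Cl2, 4 equiv), CH2Cl2, −78 → 0 °C, 1–2 h, under Ar; quench with ice/1 M HCl as soon as 15 is consumed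
Reagents that add atoms: none
Why: Chelation-directed demethylation works because boron bound to the C4 carbonyl activates only the peri 5-OMe for chloride attack, leaving the 7-, 8- and 6'-methoxy groups untouched at low temperature.

## Compound list

1 | 3,4,5-trimethoxyphenol | COc1cc(O)cc(OC)c1OC | starting material
2 | 1,2,3,5-tetramethoxybenzene | COc1cc(OC)cc(OC)c1OC | intermediate
3 | 2,3,4,6-tetramethoxyacetophenone (not isolated) | CC(=O)c1c(OC)cc(OC)c(OC)c1OC | intermediate
4 | 2-hydroxy-3,4,6-trimethoxyacetophenone | CC(=O)c1c(O)c(OC)c(OC)cc1OC | intermediate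
5 | potassium 3-acetyl-4-hydroxy-2,5,6-trimethoxyphenyl sulfate, ArOSO3K (not isolated) | CC(=O)c1c(O)c(OC)c(OC)c(OS(=O)(=O)[O-])c1OC.[K+] | intermediate
6 | 2,5-dihydroxy-3,4,6-trimethoxyacetophenone | CC(=O)c1c(O)c(OC)c(OC)c(O)c1OC | intermediate
7 | 5-benzyloxy-2-hydroxy-3,4,6-trimethoxyacetophenone | CC(=O)c1c(O)c(OC)c(OC)c(OCc2ccccc2)c1OC | intermediate
8 | 2,6-dimethoxybenzaldehyde | COc1cccc(OC)c1C=O | starting material
9 | 2-hydroxy-6-methoxybenzaldehyde | COc1cccc(O)c1C=O | intermediate
10 | 2-benzyloxy-6-methoxybenzaldehyde | COc1cccc(OCc2ccccc2)c1C=O | intermediate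
11 | 1-(5-benzyloxy-2-hydroxy-3,4,6-trimethoxyphenyl)-3-(2-benzyloxy-6-methoxyphenyl)-3-hydroxypropan-1-one, racemic (not isolated) | COc1cccc(OCc2ccccc2)c1C(O)CC(=O)c1c(O)c(OC)c(OC)c(OCc2ccccc2)c1OC | intermediate
12 | (E)-1-(5-benzyloxy-2-hydroxy-3,4,6-trimethoxyphenyl)-3-(2-benzyloxy-6-methoxyphenyl)prop-2-en-1-one | COc1cccc(OCc2ccccc2)c1/C=C/C(=O)c1c(O)c(OC)c(OC)c(OCc2ccccc2)c1OC | intermediate
13 | 6-benzyloxy-2-(2-benzyloxy-6-methoxyphenyl)-5,7,8-trimethoxychroman-4-one, racemic (not isolated) | COc1cccc(OCc2ccccc2)c1C1CC(=O)c2c(OC)c(OCc3ccccc3)c(OC)c(OC)c2O1 | intermediate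
14 | 6-benzyloxy-2-(2-benzyloxy-6-methoxyphenyl)-5,7,8-trimethoxy-4H-chromen-4-one | COc1cccc(OCc2ccccc2)c1-c1cc(=O)c2c(OC)c(OCc3ccccc3)c(OC)c(OC)c2o1 | intermediate
15 | 6-hydroxy-2-(2-hydroxy-6-methoxyphenyl)-5,7,8-trimethoxy-4H-chromen-4-one | COc1cccc(O)c1-c1cc(=O)c2c(OC)c(O)c(OC)c(OC)c2o1 | intermediate
16 | 5,6-dihydroxy-2-(2-hydroxy-6-methoxyphenyl)-7,8-dimethoxy-4H-chromen-4-one (5,6,2'-trihydroxy-7,8,6'-trimethoxyflavone) | COc1cccc(O)c1-c1cc(=O)c2c(O)c(O)c(OC)c(OC)c2o1 | target

## Step count and risk assessment

Total step count: 10.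
Longest linear sequence: 8 steps (1 → 2 → 4 → 6 → 7 → 12 → 14 → 15 → 16; steps 1–4 and 7–10). The ring B branch (steps 5–6) joins at step 7.

Three steps most likely to fail:

**Step 3 (Elbs oxidation; conversions are typically modest and the hydroquinone is air-sensitive).** The fallback sets out from 4 and comes back at 6. Phenol 4 is oxidised at its free para position with ON(SO3K)2 (potassium nitrosodisulfonate, 2.2 equiv) in aqueous KH2PO4/acetone at rt (Teuber oxidation). This gives 2-acetyl-3,5,6-trimethoxy-1,4-benzoquinone F1. The quinone is then reduced with Na2S2O4 in EtOAc/water to hydroquinone 6, which goes on into step 4.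

**Step 7 (aldol condensation between two di-ortho-substituted, electron-rich partners; may be slow or incomplete).** The fallback sets out from 10 (together with 7) and comes back at 14, replacing the aldol by an intermolecular Claisen condensation and also bypassing step 8. Aldehyde 10 is oxidised with NaClO2, NaH2PO4 and 2-methyl-2-butene in t-BuOH/water to 2-benzyloxy-6-methoxybenzoic acid F2. This is converted with (COCl)2 and catalytic DMF in CH2Cl2 into 2-benzyloxy-6-methoxybenzoyl chloride F3. The dianion of acetophenone 7 (LiN(SiMe3)2, 4 equiv, THF, −78 °C) is C-acylated with the chloride to give 1-(5-benzyloxy-2-hydroxy-3,4,6-trimethoxyphenyl)-3-(2-benzyloxy-6-methoxyphenyl)propane-1,3-dione F4. Cyclodehydration of the diketone in AcOH with NaOAc at 100 °C then gives flavone 14.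

**Step 10 (selective 5-O-demethylation on a substrate with free phenols; risk of over-demethylation at C7 and of air oxidation of the 5,6-dihydroxy product under acidic work-up).** The fallback sets out from 14 and comes back at 16 by reversing the order of the two deprotections. The 5-O-methyl group of 14 is cleaved first by magnesium chelation with MgBr2·OEt2 (3 equiv, MeCN/toluene, 80 °C), which leaves the non-chelated benzyl and methyl ethers alone. This gives 6-benzyloxy-2-(2-benzyloxy-6-methoxyphenyl)-5-hydroxy-7,8-dimethoxy-4H-chromen-4-one F5. Neutral hydrogenolysis (H2, 10% Pd/C, EtOAc/MeOH, rt) then removes both benzyl groups and delivers 16 as the last operation.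

## Further compounds

F1 | step 3 | 2-acetyl-3,5,6-trimethoxy-1,4-benzoquinone | CC(=O)C1=C(OC)C(=O)C(OC)=C(OC)C1=O
F2 | step 7 | 2-benzyloxy-6-methoxybenzoic acid | COc1cccc(OCc2ccccc2)c1C(=O)O
F3 | step 7 | 2-benzyloxy-6-methoxybenzoyl chloride | COc1cccc(OCc2ccccc2)c1C(Cl)=O
F4 | step 7 | 1-(5-benzyloxy-2-hydroxy-3,4,6-trimethoxyphenyl)-3-(2-benzyloxy-6-methoxyphenyl)propane-1,3-dione | COc1cccc(OCc2ccccc2)c1C(=O)CC(=O)c1c(O)c(OC)c(OC)c(OCc2ccccc2)c1OC
F5 | step 10 | 6-benzyloxy-2-(2-benzyloxy-6-methoxyphenyl)-5-hydroxy-7,8-dimethoxy-4H-chromen-4-one | COc1cccc(OCc2ccccc2)c1-c1cc(=O)c2c(O)c(OCc3ccccc3)c(OC)c(OC)c2o1
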